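Strategy in one sentence: the C40 skeleton is completed in the last step by a two-directional Sonogashira coupling of the all-E C22 heptaene-diyne 20 with two equivalents of the unprotected, enantiopure ring enol triflate 9.

Numbering: carotenoid numbering is used for the target and the chain (ring C1 to C6, chain C7 to C15, primed for the second half). Ring intermediates are named with IUPAC locants, in which the carbonyl or triflate carbon is C1 (carotenoid C6) and C3 and C4 become carotenoid C4 and C3.

## Structural features

The target, C40H52O4, is the all-E, C2-symmetric carotenoid (3S,4S,3'S,4'S)-7,8,7',8'-tetradehydro-β,β-carotene-3,4,3',4'-tetrol: two identical 2,6,6-trimethylcyclohexene rings (ring A, C1 to C6, and ring B, C1' to C6') are joined through C6 and C6' by an unbranched C22 chain (C7 to C7') that carries methyl groups on C9, C13, C13' and C9'. The chain holds two triple bonds (C7≡C8 and C7'≡C8') and seven E double bonds, which together with the ring double bonds C5=C6 and C5'=C6' form one continuous nonaene-diyne chromophore. Each ring carries a trans-3,4-diol in which the homoallylic carbinol C3 and the allylic carbinol C4 stand next to each other and are both S; the two pairs are separated by the achiral chain, so neither can control the other and each must be set in the absolute sense. Fragile groups are the allylic hydroxyls at C4 and C4', which ionize under acid to cations delocalized into the chromophore, the polyene itself (light, oxygen, acid), and the C9=C10 and C9'=C10' bonds, whose Z forms are hardly penalized next to a linear alkyne, so that any equilibrating treatment erodes the all-E geometry. The real difficulty lies in the two junctions C5=C6–C7≡C8 and their primed counterparts, where an alkyne sits on a tetrasubstituted ring carbon between the C5 methyl group and the gem-dimethyl carbon C1, and in completing the chromophore without isomerization or acid while four hydroxyls are present. The key step exploits exactly these atoms: C7 and C7' are sp carbons, and C6 and C6' are former carbonyl carbons of a ketone that can enolize only toward C5 because C1 is quaternary, so each ring is available as a single enol triflate and the C2 axis through C15=C15' allows both C6–C7 bonds to be made in one two-directional operation.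

## Logic of the disconnections

22 to 9 and 20 (through 21). The C6–C7 and C6'–C7' bonds are cut together. They are the only bonds of the chromophore that can be opened without opening a C=C bond, and cutting them at the ring puts every stereocenter into one small piece used twice (9) and every chain double bond into one achiral piece (20). The gain is the largest available: a C40 compound with four stereocenters falls to C9 and C22, and because 9 carries free hydroxyls the coupled product is 22 itself. The forward step must form an sp2–sp bond at a tetrasubstituted ring carbon flanked by a methyl and a gem-dimethyl group, do so twice on one chain by way of 21, tolerate two free hydroxyls per ring and leave nine C=C bonds untouched. The neighbouring C8–C9 bonds are not chosen because cutting there would add a two-carbon homologation to the ring series and still leave the hindered ring–alkyne bond to be made.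

20 to 19. The two terminal C(sp)–H bonds are traced back to C–Si bonds. The silyl groups make the chain termini inert to the strong base of the chain-building step. The gain is a stable, storable precursor; the demand is a desilylation mild enough for a heptaene.

19 to 15 and 16 (through 17 and 18). The C11=C12 and C11'=C12' double bonds are cut. This places the central triene with both trisubstituted E bonds (C13=C14, C13'=C14') in 16 and the E C9=C10 bond with the masked alkyne in 15, so the chain is made from two small pieces of fixed geometry. The forward olefination must be E-selective at two new disubstituted bonds and must react through the α-carbon of 17 at both aldehyde groups, the second by way of 18.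

15 to 14, 13 and 10 (through 11 and 12). The C11–P bond, then the C11–Br bond, then the C–Si bond are cut, which leads back to 10, where the E C9=C10 bond already exists. Nothing is gained in skeleton; the demand is that substitution at the primary allylic carbon of 13 and 14 proceeds without allylic shift or E/Z change.

9 to 8 and 6 (through 7). The two O–Si bonds and then the O–S bond are cut, so that the C5=C6 ring double bond (carotenoid numbering) is traced back to the carbonyl group of 6. Because the other α-carbon of 6 is quaternary, 7 can form in one direction only. The demand is that 7 is trapped on oxygen before it can expel the β-silyloxy group, and that the silyl ethers of 8 are removed without harm to the triflate.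

6 to 5 and 4. One O–Si bond is cut, then the α-C–H bond of 5 is traced back to the α-C–O bond of the oxirane in 4. The oxirane is a latent β-hydroxyl whose C–O bond at the β-carbon is already trans to the neighbouring silyloxy group, so the trans-diol relation is decided in 4. The forward reduction must cleave only the α-C–O bond and must not dehydrate the β-hydroxy ketone.

4 to 3, 2 and 1. The two C–O bonds of the oxirane are cut (both on one face of the enone), then the O–Si bond, then the carbinol C–H bond. The single absolute stereocenter of 2 arises from the achiral 1 by reduction of the unhindered carbonyl, and this center then directs the epoxidation. The demand is regio- and enantioselective reduction of one of two carbonyls in 1 and anti facial selectivity in the epoxidation of 3.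

## Other disconnections considered

Alternative 1: the first plan that comes to mind cuts C11=C12 and C11'=C12' of the finished skeleton. The forward key step is a double Wittig olefination of 16 with two equivalents of the C15 phosphonium bromide A1, giving the tetraacetate A2, followed by ester cleavage to 22. The chosen plan is preferred on three grounds:
- The semi-stabilized ylide of A1 should form both new double bonds as E/Z mixtures, and the usual thermal or iodine equilibration would also populate the 9Z and 9'Z forms next to the alkynes.
- A1 has to be made under acidic phosphonium-forming conditions while carrying the allylic C4 oxygen.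
- The enantiopure ring is carried through a longer linear sequence (acetylide addition, dehydration, salt formation, olefination, deprotection on the C40 stage).

The chosen last step forms no C=C bond and needs no deprotection.

Alternative 2: the C15=C15' bond is cut, which uses the C2 symmetry as a dimerization. The forward key step is a reductive carbonyl homocoupling (McMurry reaction, TiCl3/LiAlH4) of two molecules of the C20 aldehyde A3, followed by desilylation. The chosen plan is preferred because:
- Low-valent titanium is expected to bind the conjugated enyne as a titanacyclopropene and to deoxygenate the allylic C4 silyloxy group.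
- The central double bond would form without geometric control.
- A3 requires an eleven-carbon linear extension on the enantiopure ring for the gain of a single bond.

Alternative 3: the skeleton is kept and the C4–H and C4'–H bonds are cut, so that C4 and C4' are set last. The forward key step is a two-directional 1,2-reduction of both ring ketones of (3S,3'S)-7,8,7',8'-tetradehydroastaxanthin A4. The chosen plan is preferred because:
- Hydride delivery to an α-hydroxy enone is steered by two opposing effects: chelation through the C3 oxygen leads to the cis diol, and axial approach on the non-chelated ring leads to the trans diol.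
- Any shortfall in selectivity is multiplied over two ends into three diastereomers of nearly equal polarity.
- The α-ketol of A4 enolizes toward C3 under base.
- A4 needs the same chain chemistry as 22 in addition to its own ring synthesis.

In the chosen plan the trans relation is fixed on a C9 ring by anti epoxidation, where minor isomers can be removed on a small molecule.

Key step: step 13

Assumptions:
- The ketoreductase of step 1 is taken to have the facial preference of the levodione reductases that form (4R)-actinol, which corresponds to (4S) in 2.
- Compounds 1, 10 and 16 are taken as commercial.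

## Steps

Step 1
Reactants: 1 2,6,6-trimethylcyclohex-2-ene-1,4-dione (ketoisophorone)
Product: 2 (4S)-4-hydroxy-2,6,6-trimethylcyclohex-2-en-1-one
Conditions: ketoreductase (short-chain dehydrogenase class, levodione-reductase type), NAD+ (cat.), formate dehydrogenase, HCO2Na, phosphate buffer pH 7, 30 °C
Reagents that add atoms: none
Why: Enzymatic carbonyl reduction by an NADH-dependent ketoreductase; only the C4 carbonyl is accessible because C1 is flanked by C(CH3)2 and C–CH3, and hydride delivery within the active site to one face of C4 sets the (4S) carbinol, the sole absolute stereocenter from which all others are relayed.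

Step 2
Reactants: 2 (4S)-4-hydroxy-2,6,6-trimethylcyclohex-2-en-1-one
Product: 3 (4S)-4-[(tert-butyldimethylsilyl)oxy]-2,6,6-trimethylcyclohex-2-en-1-one
Conditions: TBSCl, imidazole, DMF, 23 °C
Reagents that add atoms: tert-butyldimethylsilyl chloride, CC(C)(C)[Si](C)(C)Cl
Why: Standard silylation of a secondary alcohol; the bulky silyl ether is needed as the steric director of the next step and no stereocenter is touched.

Step 3
Reactants: 3 (4S)-4-[(tert-butyldimethylsilyl)oxy]-2,6,6-trimethylcyclohex-2-en-1-one
Product: 4 (2R,3R,4S)-4-[(tert-butyldimethylsilyl)oxy]-2,3-epoxy-2,6,6-trimethylcyclohexan-1-one (oxirane oxygen trans to the silyloxy group)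
Conditions: t-BuOOH (decane), BnMe3NOH (Triton B, cat.), THF, 0 °C
Reagents that add atoms: tert-butyl hydroperoxide, CC(C)(C)OO
Why: Weitz–Scheffer nucleophilic epoxidation: the hydroperoxide anion adds to C3 of the enone and the enolate closes the oxirane on C2; attack occurs on the face anti to the adjacent C4 silyloxy group, which sets C3 (and C2) so that the new C3–O bond is trans to the C4–O bond.

Step 4
Reactants: 4 (2R,3R,4S)-4-[(tert-butyldimethylsilyl)oxy]-2,3-epoxy-2,6,6-trimethylcyclohexan-1-one
Product: 5 (3S,4S)-4-[(tert-butyldimethylsilyl)oxy]-3-hydroxy-2,6,6-trimethylcyclohexan-1-one (3-OH trans to 4-OSi; mixture of epimers at C2)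
Conditions: SmI2 (2.2 equiv), THF/MeOH, −90 °C
Reagents that add atoms: none
Why: Reductive opening of an α,β-epoxy ketone: divalent samarium gives a ketyl that cleaves the adjacent C2–O bond, and a second electron and methanol give the β-hydroxy ketone; the C3–O bond is never broken, so the trans relation to C4 is kept, and the C2 center formed on protonation is of no consequence because it becomes sp2 in step 6.

Step 5
Reactants: 5 (3S,4S)-4-[(tert-butyldimethylsilyl)oxy]-3-hydroxy-2,6,6-trimethylcyclohexan-1-one
Product: 6 (3S,4S)-3,4-bis[(tert-butyldimethylsilyl)oxy]-2,6,6-trimethylcyclohexan-1-one (mixture of epimers at C2)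
Conditions: TBSOTf, 2,6-lutidine, CH2Cl2, −78 to 0 °C
Reagents that add atoms: tert-butyldimethylsilyl trifluoromethanesulfonate, CC(C)(C)[Si](C)(C)OS(=O)(=O)C(F)(F)F
Why: Silylation of a hindered secondary alcohol with a silyl triflate and a non-nucleophilic base, mild enough to avoid dehydration of the β-hydroxy ketone; since both oxygens end with the same group, any 1,2-silyl shift is without consequence.

Step 6
Reactants: 6 (3S,4S)-3,4-bis[(tert-butyldimethylsilyl)oxy]-2,6,6-trimethylcyclohexan-1-one
Product: 8 (3S,4S)-3,4-bis[(tert-butyldimethylsilyl)oxy]-2,6,6-trimethylcyclohex-1-en-1-yl trifluoromethanesulfonate, via lithium enolate 7 (not isolated)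
Conditions: LiN(i-Pr)2, THF, −78 °C; then Comins' reagent, −78 to −20 °C
Reagents that add atoms: N-(5-chloropyridin-2-yl)-1,1,1-trifluoro-N-(trifluoromethylsulfonyl)methanesulfonamide (Comins' reagent), O=S(=O)(N(c1ccc(Cl)cn1)S(=O)(=O)C(F)(F)F)C(F)(F)F
Why: Enol triflate synthesis by kinetic deprotonation and O-triflation; C6 is quaternary, so only C2 can be deprotonated and both C2 epimers of 6 converge on the single enolate 7, while the low temperature and the lithium counter-ion hold back loss of the β-silyloxy group.

Step 7
Reactants: 8 (3S,4S)-3,4-bis[(tert-butyldimethylsilyl)oxy]-2,6,6-trimethylcyclohex-1-en-1-yl trifluoromethanesulfonate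
Product: 9 (3S,4S)-3,4-dihydroxy-2,6,6-trimethylcyclohex-1-en-1-yl trifluoromethanesulfonate
Conditions: HF·pyridine, pyridine/THF, 0 to 23 °C
Reagents that add atoms: none
Why: Fluoride-mediated cleavage of both silyl ethers under buffered conditions; the enol triflate is inert to HF·pyridine and its electron-poor double bond disfavours ionization of the allylic C–O bond, so the acid-sensitive deprotection is done here and not on the C40 stage.

Step 8
Reactants: 10 (2E)-3-methylpent-2-en-4-yn-1-ol
Product: 13 (2E)-3-methyl-5-(trimethylsilyl)pent-2-en-4-yn-1-ol, via dilithium alkoxide acetylide 11 (not isolated), via bis-silylated enynol 12 (not isolated)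
Conditions: n-BuLi (2.1 equiv), THF, −78 to 0 °C; Me3SiCl (2.2 equiv); then 1 M HCl, 23 °C
Reagents that add atoms: chlorotrimethylsilane, C[Si](C)(C)Cl
Why: Double deprotonation (O–H and C(sp)–H), double silylation and selective hydrolysis of the labile O–Si bond on acidic work-up leave the C-silyl alkyne; the E double bond is not involved.

Step 9
Reactants: 13 (2E)-3-methyl-5-(trimethylsilyl)pent-2-en-4-yn-1-ol
Product: 14 [(3E)-5-bromo-3-methylpent-3-en-1-yn-1-yl]trimethylsilane
Conditions: CBr4, PPh3, CH2Cl2, 0 °C
Reagents that add atoms: tetrabromomethane, BrC(Br)(Br)Br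
Why: Appel bromination by SN2 displacement of the oxyphosphonium group at the primary allylic carbon under neutral conditions, so neither allylic shift nor E/Z change is expected.

Step 10
Reactants: 14 [(3E)-5-bromo-3-methylpent-3-en-1-yn-1-yl]trimethylsilane
Product: 15 diethyl [(2E)-3-methyl-5-(trimethylsilyl)pent-2-en-4-yn-1-yl]phosphonate
Conditions: P(OEt)3, neat, 110 °C
Reagents that add atoms: triethyl phosphite, CCOP(OCC)OCC
Why: Michaelis–Arbuzov reaction: SN2 attack of phosphorus at the primary allylic bromide and dealkylation of the phosphonium intermediate by bromide; the double bond geometry is retained.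

Step 11
Reactants: 15 diethyl [(2E)-3-methyl-5-(trimethylsilyl)pent-2-en-4-yn-1-yl]phosphonate (2.3 equiv); 16 (2E,4E,6E)-2,7-dimethylocta-2,4,6-trienedial
Product: 19 (3E,5E,7E,9E,11E,13E,15E)-3,7,12,16-tetramethyl-1,18-bis(trimethylsilyl)octadeca-3,5,7,9,11,13,15-heptaene-1,17-diyne, via lithiated phosphonate 17 (not isolated), via mono-olefinated aldehyde 18 (not isolated)
Conditions: n-BuLi, THF/DMPU, −78 °C; then 16, −78 to 0 °C, dark
Reagents that add atoms: none
Why: Two-directional Horner–Wadsworth–Emmons olefination: the allylic phosphonate carbanion 17 attacks each aldehyde group through its α-carbon and syn elimination of phosphate from the equilibrated oxaphosphetane gives the E alkene at C11=C12 and C11'=C12'; the double bonds already present in 15 and 16 are not involved and keep their geometry.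

Step 12
Reactants: 19 (3E,5E,7E,9E,11E,13E,15E)-3,7,12,16-tetramethyl-1,18-bis(trimethylsilyl)octadeca-3,5,7,9,11,13,15-heptaene-1,17-diyne
Product: 20 (3E,5E,7E,9E,11E,13E,15E)-3,7,12,16-tetramethyloctadeca-3,5,7,9,11,13,15-heptaene-1,17-diyne
Conditions: K2CO3 (cat.), MeOH/THF, 23 °C, dark, argon
Reagents that add atoms: none
Why: Protodesilylation of alkynylsilanes: methoxide attacks silicon and the acetylide is protonated by methanol; the conditions are too mild to move any double bond, and 20 is used at once.

Step 13
Reactants: 9 (3S,4S)-3,4-dihydroxy-2,6,6-trimethylcyclohex-1-en-1-yl trifluoromethanesulfonate (2.4 equiv); 20 (3E,5E,7E,9E,11E,13E,15E)-3,7,12,16-tetramethyloctadeca-3,5,7,9,11,13,15-heptaene-1,17-diyne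
Product: 22 (all-E)-(3S,4S,3'S,4'S)-7,8,7',8'-tetradehydro-β,β-carotene-3,4,3',4'-tetrol (target), via mono-coupled diol 21 (not isolated)
Conditions: Pd(PPh3)4 (10 mol %), CuI (20 mol %), i-Pr2NH, THF, 45 °C, degassed, dark
Reagents that add atoms: none
Why: Two-directional Sonogashira coupling: zerovalent palladium inserts into the C–O bond of the enol triflate of 9, the copper acetylide formed from one terminus of 20 with CuI and the amine transmetalates, and reductive elimination forms the C6–C7 bond to give 21, whose remaining terminus repeats the cycle to form C6'–C7'. The closest known reaction type is the Sonogashira coupling of 2,6,6-trimethylcyclohexenyl triflates with terminal enynes; the hindered partner is the triflate, while the sp terminus of the alkyne is sterically undemanding, which is why this polarity is chosen. No ring is closed and no stereocenter is created; the four carbinol centers of the two molecules of 9 are spectators. The step forms no C=C bond, so all nine double bonds keep the geometry they had in 9 and 20 and no equilibration toward 9Z forms is needed. The step needs cross-coupling to outrun oxidative dimerization of the alkyne, which is secured by exclusion of oxygen and an excess of 9. It also needs tolerance of the free diols, which is secured because an unactivated allylic hydroxyl is not ionized by zerovalent palladium and is not touched by the amine. Both termini of 20 are identical by symmetry, so no site selectivity is required and 21 converges on 22.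

## Compound list

1 | 2,6,6-trimethylcyclohex-2-ene-1,4-dione (ketoisophorone) | CC1=CC(=O)CC(C)(C)C1=O | starting material
2 | (4S)-4-hydroxy-2,6,6-trimethylcyclohex-2-en-1-one | CC1=C[C@@H](O)CC(C)(C)C1=O | intermediate
3 | (4S)-4-[(tert-butyldimethylsilyl)oxy]-2,6,6-trimethylcyclohex-2-en-1-one | CC1=C[C@@H](O[Si](C)(C)C(C)(C)C)CC(C)(C)C1=O | intermediate
4 | (2R,3R,4S)-4-[(tert-butyldimethylsilyl)oxy]-2,3-epoxy-2,6,6-trimethylcyclohexan-1-one | C[C@@]12O[C@@H]1[C@@H](O[Si](C)(C)C(C)(C)C)CC(C)(C)C2=O | intermediate
5 | (3S,4S)-4-[(tert-butyldimethylsilyl)oxy]-3-hydroxy-2,6,6-trimethylcyclohexan-1-one (C2 epimers) | CC1[C@H](O)[C@@H](O[Si](C)(C)C(C)(C)C)CC(C)(C)C1=O | intermediate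
6 | (3S,4S)-3,4-bis[(tert-butyldimethylsilyl)oxy]-2,6,6-trimethylcyclohexan-1-one (C2 epimers) | CC1[C@H](O[Si](C)(C)C(C)(C)C)[C@@H](O[Si](C)(C)C(C)(C)C)CC(C)(C)C1=O | intermediate
7 | lithium enolate of 6 | [Li+].CC1=C([O-])C(C)(C)C[C@H](O[Si](C)(C)C(C)(C)C)[C@H]1O[Si](C)(C)C(C)(C)C | intermediate
8 | (3S,4S)-3,4-bis[(tert-butyldimethylsilyl)oxy]-2,6,6-trimethylcyclohex-1-en-1-yl trifluoromethanesulfonate | CC1=C(OS(=O)(=O)C(F)(F)F)C(C)(C)C[C@H](O[Si](C)(C)C(C)(C)C)[C@H]1O[Si](C)(C)C(C)(C)C | intermediate
9 | (3S,4S)-3,4-dihydroxy-2,6,6-trimethylcyclohex-1-en-1-yl trifluoromethanesulfonate | CC1=C(OS(=O)(=O)C(F)(F)F)C(C)(C)C[C@H](O)[C@H]1O | intermediate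
10 | (2E)-3-methylpent-2-en-4-yn-1-ol | OC/C=C(C)/C#C | starting material
11 | dilithium alkoxide acetylide of 10 | [Li+].[Li+].[O-]C/C=C(C)/C#[C-] | intermediate
12 | trimethyl{[(2E)-3-methyl-5-(trimethylsilyl)pent-2-en-4-yn-1-yl]oxy}silane | C[Si](C)(C)OC/C=C(C)/C#C[Si](C)(C)C | intermediate
13 | (2E)-3-methyl-5-(trimethylsilyl)pent-2-en-4-yn-1-ol | OC/C=C(C)/C#C[Si](C)(C)C | intermediate
14 | [(3E)-5-bromo-3-methylpent-3-en-1-yn-1-yl]trimethylsilane | BrC/C=C(C)/C#C[Si](C)(C)C | intermediate
15 | diethyl [(2E)-3-methyl-5-(trimethylsilyl)pent-2-en-4-yn-1-yl]phosphonate | CCOP(=O)(OCC)C/C=C(C)/C#C[Si](C)(C)C | intermediate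
16 | (2E,4E,6E)-2,7-dimethylocta-2,4,6-trienedial | O=C/C(C)=C/C=C/C=C(C)/C=O | starting material
17 | lithium salt of the α-carbanion of 15 | [Li+].CCOP(=O)(OCC)[CH-]/C=C(C)/C#C[Si](C)(C)C | intermediate
18 | (2E,4E,6E,8E,10E)-2,7,11-trimethyl-13-(trimethylsilyl)trideca-2,4,6,8,10-pentaen-12-ynal | C[Si](C)(C)C#C/C(C)=C/C=C/C(C)=C/C=C/C=C(C)/C=O | intermediate
19 | (3E,5E,7E,9E,11E,13E,15E)-3,7,12,16-tetramethyl-1,18-bis(trimethylsilyl)octadeca-3,5,7,9,11,13,15-heptaene-1,17-diyne | C[Si](C)(C)C#C/C(C)=C/C=C/C(C)=C/C=C/C=C(C)/C=C/C=C(\C)C#C[Si](C)(C)C | intermediate
20 | (3E,5E,7E,9E,11E,13E,15E)-3,7,12,16-tetramethyloctadeca-3,5,7,9,11,13,15-heptaene-1,17-diyne | C#C/C(C)=C/C=C/C(C)=C/C=C/C=C(C)/C=C/C=C(\C)C#C | intermediate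
21 | (1S,2S)-3,5,5-trimethyl-4-[(3E,5E,7E,9E,11E,13E,15E)-3,7,12,16-tetramethyloctadeca-3,5,7,9,11,13,15-heptaene-1,17-diyn-1-yl]cyclohex-3-ene-1,2-diol | CC1=C(C#C/C(C)=C/C=C/C(C)=C/C=C/C=C(C)/C=C/C=C(\C)C#C)C(C)(C)C[C@H](O)[C@H]1O | intermediate
22 | (all-E)-(3S,4S,3'S,4'S)-7,8,7',8'-tetradehydro-β,β-carotene-3,4,3',4'-tetrol | CC1=C(C#C/C(C)=C/C=C/C(C)=C/C=C/C=C(C)/C=C/C=C(\C)C#CC2=C(C)[C@H](O)[C@@H](O)CC2(C)C)C(C)(C)C[C@H](O)[C@H]1O | target

## Step count and risk

Total step count: 13 (ring series steps 1 to 7, chain series steps 8 to 12, union in step 13).
Longest linear sequence: 8 steps (steps 1 to 7 and step 13, from 1 to 22); the chain branch is 6 steps (steps 8 to 13).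

Least certain steps:

Step 13 (key step). Most likely failure: slow oxidative addition at the hindered, electron-rich tetrasubstituted triflate, so that the copper acetylides of 20 dimerize oxidatively or the heptaene isomerizes and degrades during prolonged warming. The fallback moves the hindered coupling onto a small, robust alkyne and completes the chain afterwards. It sets out from 8 and 15 (with 16) and comes back at 22:
- 15 would be desilylated (K2CO3, MeOH) to diethyl [(2E)-3-methylpent-2-en-4-yn-1-yl]phosphonate F1.
- F1 would be coupled with 8 (Pd(PPh3)4, CuI, Et3N, DMF, 60 °C, conditions that a small enyne tolerates) to the ring-bearing C15 phosphonate F2.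
- Two equivalents of lithiated F2 would be condensed with 16 in a double Horner–Wadsworth–Emmons olefination to the tetrakis(tert-butyldimethylsilyl) ether of the target F3.
- Bu4NF in THF would then give 22.

Step 6. Most likely failure: E1cB loss of the β-silyloxy group from the enolate, or incomplete deprotonation of the hindered tertiary α-C–H, because the C3–O bond can align with the enolate π system. The fallback avoids any enolate by forming the C6–C7 bonds through carbonyl addition. It sets out from 6 and 20 and comes back at 22:
- 20 would be converted with n-BuLi into its dilithium bis-acetylide F4.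
- F4 would be added to two equivalents of 6 in the presence of CeCl3 to give the bis(tertiary propargylic alcohol) F5.
- Double dehydration with POCl3 in pyridine, which can only proceed toward the hydrogen-bearing carbon C5 (C1 being quaternary), would give the tetrakis(tert-butyldimethylsilyl) ether F3 already described.
- Bu4NF would give 22.

Step 3. Most likely failure: insufficient facial selectivity in the hydroperoxide addition, or erosion of the C4 center by γ-deprotonation under the basic conditions, because substrate control rests on a single adjacent substituent. The fallback replaces epoxidation and reductive opening by a catalyst-controlled conjugate addition. It sets out from 3 and comes back at 5: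
- Copper-catalysed conjugate borylation (B2pin2, CuCl, NaOt-Bu, a chiral bisphosphine chosen to reinforce attack anti to the silyloxy group, MeOH, THF) would give the β-boryl ketone F6.
- Oxidation with NaBO3 in THF/water, which proceeds with retention at carbon, would give 5.

Step 11. Most likely failure: incomplete E selectivity at the two new double bonds and partial reaction of the ambident carbanion through its γ-carbon, errors that are doubled because two termini react. The fallback builds the same chain by stereospecific cross-coupling in place of carbonyl olefination. It sets out from 16 and comes back at 19: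
- Twofold Takai iodo-olefination of 16 (CHI3, CrCl2, THF) would give the bis(E-alkenyl iodide) F7.
- Carboalumination of commercial or freshly prepared (trimethylsilyl)buta-1,3-diyne (Me3Al, Cp2ZrCl2), a syn addition, would give the E-alkenylalane F8.
- F8 would be coupled in the same flask with F7 (Pd(PPh3)4, ZnCl2, THF, Negishi-type coupling) to give 19 with all double bonds of defined geometry.

Step 1. Most likely failure: insufficient regio- or enantioselectivity of the available ketoreductases, because the facial preference on this ene-dione is assumed and not guaranteed. The fallback separates reduction and stereoselection. It sets out from 1 and comes back at 2: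
- Reduction with NaBH4/CeCl3 at −78 °C at the unhindered carbonyl would give the racemic alcohol F9.
- Lipase-catalysed acylation with vinyl acetate (kinetic resolution by a serine hydrolase chosen to acylate the 4R enantiomer) would convert the unwanted enantiomer into the (4R)-acetate F10 and leave 2.

## Further compounds

F1 | step 13 | diethyl [(2E)-3-methylpent-2-en-4-yn-1-yl]phosphonate | CCOP(=O)(OCC)C/C=C(C)/C#C
F2 | step 13 | diethyl [(2E)-5-[(3S,4S)-3,4-bis[(tert-butyldimethylsilyl)oxy]-2,6,6-trimethylcyclohex-1-en-1-yl]-3-methylpent-2-en-4-yn-1-yl]phosphonate | CCOP(=O)(OCC)C/C=C(C)/C#CC1=C(C)[C@H](O[Si](C)(C)C(C)(C)C)[C@@H](O[Si](C)(C)C(C)(C)C)CC1(C)C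
F3 | step 13 | 3,4,3',4'-tetrakis-O-(tert-butyldimethylsilyl) ether of 22 | CC1=C(C#C/C(C)=C/C=C/C(C)=C/C=C/C=C(C)/C=C/C=C(\C)C#CC2=C(C)[C@H](O[Si](C)(C)C(C)(C)C)[C@@H](O[Si](C)(C)C(C)(C)C)CC2(C)C)C(C)(C)C[C@H](O[Si](C)(C)C(C)(C)C)[C@H]1O[Si](C)(C)C(C)(C)C
F4 | step 6 | dilithium bis-acetylide of 20 | [Li+].[Li+].[C-]#C/C(C)=C/C=C/C(C)=C/C=C/C=C(C)/C=C/C=C(\C)C#[C-]
F5 | step 6 | (3S,4S,3'S,4'S)-3,4,3',4'-tetrakis[(tert-butyldimethylsilyl)oxy]-7,8,7',8'-tetradehydro-5,6,5',6'-tetrahydro-β,β-carotene-6,6'-diol (epimers at C5, C6, C5', C6') | CC1[C@H](O[Si](C)(C)C(C)(C)C)[C@@H](O[Si](C)(C)C(C)(C)C)CC(C)(C)C1(O)C#C/C(C)=C/C=C/C(C)=C/C=C/C=C(C)/C=C/C=C(\C)C#CC1(O)C(C)[C@H](O[Si](C)(C)C(C)(C)C)[C@@H](O[Si](C)(C)C(C)(C)C)CC1(C)C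
F6 | step 3 | (3S,4S)-4-[(tert-butyldimethylsilyl)oxy]-2,6,6-trimethyl-3-(4,4,5,5-tetramethyl-1,3,2-dioxaborolan-2-yl)cyclohexan-1-one (C2 epimers) | CC1[C@H](B2OC(C)(C)C(C)(C)O2)[C@@H](O[Si](C)(C)C(C)(C)C)CC(C)(C)C1=O
F7 | step 11 | (1E,3E,5E,7E,9E)-1,10-diiodo-3,8-dimethyldeca-1,3,5,7,9-pentaene | I/C=C/C(C)=C/C=C/C=C(C)/C=C/I
F8 | step 11 | dimethyl[(1E)-2-methyl-4-(trimethylsilyl)but-1-en-3-yn-1-yl]alumane | C[Al](C)/C=C(C)/C#C[Si](C)(C)C
F9 | step 1 | racemic 4-hydroxy-2,6,6-trimethylcyclohex-2-en-1-one | CC1=CC(O)CC(C)(C)C1=O
F10 | step 1 | (4R)-4-acetoxy-2,6,6-trimethylcyclohex-2-en-1-one | CC1=C[C@H](OC(C)=O)CC(C)(C)C1=O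
A1 | alternative 1 | [(2E)-5-[(3S,4S)-3,4-diacetoxy-2,6,6-trimethylcyclohex-1-en-1-yl]-3-methylpent-2-en-4-yn-1-yl]triphenylphosphonium bromide | [Br-].CC1=C(C#C/C(C)=C/C[P+](c2ccccc2)(c2ccccc2)c2ccccc2)C(C)(C)C[C@H](OC(C)=O)[C@H]1OC(C)=O
A2 | alternative 1 | 3,4,3',4'-tetra-O-acetate of 22 | CC1=C(C#C/C(C)=C/C=C/C(C)=C/C=C/C=C(C)/C=C/C=C(\C)C#CC2=C(C)[C@H](OC(C)=O)[C@@H](OC(C)=O)CC2(C)C)C(C)(C)C[C@H](OC(C)=O)[C@H]1OC(C)=O
A3 | alternative 2 | (2E,4E,6E)-9-[(3S,4S)-3,4-bis[(tert-butyldimethylsilyl)oxy]-2,6,6-trimethylcyclohex-1-en-1-yl]-3,7-dimethylnona-2,4,6-trien-8-ynal | CC1=C(C#C/C(C)=C/C=C/C(C)=C/C=O)C(C)(C)C[C@H](O[Si](C)(C)C(C)(C)C)[C@H]1O[Si](C)(C)C(C)(C)C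
A4 | alternative 3 | (3S,3'S)-7,8,7',8'-tetradehydroastaxanthin (3,3'-dihydroxy-7,8,7',8'-tetradehydro-β,β-carotene-4,4'-dione) | CC1=C(C#C/C(C)=C/C=C/C(C)=C/C=C/C=C(C)/C=C/C=C(\C)C#CC2=C(C)C(=O)[C@@H](O)CC2(C)C)C(C)(C)C[C@H](O)C1=O
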